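3 questions stand on this flask, and two of them concern 4.0 d, so my decision about charge and waiting time hangs on those.

| setting | green | grey | flask |
|---|---|---|---|
| Q | 0.025 M | 0.10 M | 0.050 M |
| remark | run made earlier | run made earlier |  |
| time |  |  | 4.0 d |

- green (time / d: G / %, E / %): 0.167: 4.4, 29.3; 0.500: 8.6, 15.2; 0.833: 10.4, 11.6; 1.25: 11.7, 7.7; 2.08: 14.4, 4.5; 2.50: 13.9, 3.9; 3.00: 14.8, 2.8
- grey (time / d: G / %, E / %): 0.250: 5.1, 23.9; 0.417: 7.5, 16.8; 0.625: 8.5, 12.2; 0.833: 9.7, 10.3; 1.25: 10.4, 8.9; 2.00: 12.0, 5.3; 3.00: 13.4, 3.1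

(standard deviation of a reading: 1 percentage point)

- ratio of G to E at 2.0 min
- ratio of G to E at 4.0 d
- which of G and E there is more of at 4.0 d



At 0.833 d the green run shows E at 11.6 % and the grey run shows 10.3 %, though grey was charged 4.00 times as much. That gap of 1.3 percentage points is close to the scatter, so I leave the charge at 0.050 M.

The waiting time depends on how fast E fades. 0.526 d⁻¹ is my tail rate, the apparent first-order rate constant of the late fall of E: the logarithmic falls of E over the last readings of both runs, summed, divided by the summed time spans. Integrating that rate gives an exponential. From the geometric mean of the two readings at 3.00 d, E at 4.0 d comes to 1.74 %.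

I carry G flat from that same time at the geometric mean of its two readings, 14.1 %, so in my estimate G leads and my ratio is 8.09. E then stands against a scatter of 1 point, so I keep the time and repeat the E reading at the end. The 2.0 min ratio lies far before the first reading at 0.167 d, and I commit to no number there.

The forecast gives 0.001 at 2.0 min, 8 at 4.0 d, and G ahead, holding that G seems to “come from E rather than in parallel with it”.

The flask gives 0.0260 at 2.0 min and 7.71 at 4.0 d, with G ahead, 13.2 % against 1.71 % of E.

    Q ⇌ E (K = 1.00, k = 2.50 × 10⁻⁴ s⁻¹)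
    Q ⇌ G (K = 4.00, k = 6.40 × 10⁻⁶ s⁻¹)
    E → X (k = 2.00 × 10⁻⁸ s⁻¹)
    E → D (k = 2.90 × 10⁻⁵ s⁻¹)
    Q ⇌ L (K = 1.60, k = 5.10 × 10⁻⁵ s⁻¹)

At the start, the forward step of Q to E runs 39 times the forward step of Q to G, each taken alone. In this flask E falls from 5.15 % at 2.00 d to 1.71 % at 4.00 d, a tail rate of 0.551 d⁻¹ beside my 0.526 d⁻¹. My tail reckoning contains no charge, so it gives 1.74 % for the flask charged with 0.085 M of Q too, and that flask holds 1.71 % of E at 4.00 d.

The numbers in the tables stem from a simulated flask for an exercise; scatter was added.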